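**Plan**

- Retrosynthesis: the acetate (C13–O) and tiglate (C8–O) are removed. The lactone carbonyl C12 is taken out as CO, which opens the butenolide to a ten-membered 2,3-allenol. The ring bond C7–C8 is cut to an open-chain (Z)-enal carrying a propargylic halide. Then C6–C7, the epoxide oxygen, the C10 methyl and C1–C10 are cut, back to geranyl acetate, methyl propiolate and propargyl chloride.
- Feature used: the butenolide β-carbon C7 lies between two carbinol carbons (C6, C8) and its α-carbon C11 bears the CH2O carbon C13. C6–C7–C11–C13 is therefore a but-2-yne-1,4-diol array and C7 is the γ-carbon of a propargylic metal. Its SE2' attack on C8 closes the ten-membered carbocycle and leaves the allene C7=C11=C13, which is the butenolide minus CO.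
- Forward order: C1–C6 chain from geranyl acetate; C8–C10 added at C1 (propiolate, then methyl cuprate); C7/C11/C13 added at C6 (chloropropyne); ten-membered ring by C7–C8 closure; five-membered lactone last by chlorocyclocarbonylation; chloride exchanged for acetate.
- Stereochemistry: C1 and C6 by catalyst-controlled alkynylations; C4/C5 by hydroxyl-directed epoxidation from C6 under 1,3-allylic strain; C8 by substrate control in the ring closure (relay from C1 across the Z alkene). E C4=C5 comes from geraniol, Z C9=C10 from syn-carbocupration, the E tiglate from tigloyl chloride.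

Key step: step 12

Remark: positions are numbered as in germacranolides: C1 (CHOH), C2, C3, C4 (epoxide C–CH3), C5 (epoxide CH), C6 (lactone CH–O), C7 (butenolide β-C), C8 (CH–O-acyl), C9=C10 (Z, C10 bears CH3), C11 (butenolide α-C), C12 (lactone C=O), C13 (CH2OAc). The 2-methylbut-2-enoate is the E isomer (tiglate). TBS = tert-butyldimethylsilyl, TES = triethylsilyl.

**Route**

Step 1
Reactants: 1 geranyl acetate
Product: 3 (2E)-3-methyl-6-oxohex-2-en-1-yl acetate, via 6,7-epoxygeranyl acetate 2 (not isolated)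
Conditions: mCPBA, CH2Cl2, 0 °C; then H5IO6, THF–H2O, 0 °C
Reagents that add atoms: mCPBA, OOC(=O)c1cccc(Cl)c1
Why: Prilezhaev epoxidation takes the electron-rich 6,7-alkene remote from the acetate, and periodic acid cleaves the epoxide through its glycol to the aldehyde and acetone, leaving the (E)-allylic acetate untouched; no stereocentre is formed.

Step 2
Reactants: 3 (2E)-3-methyl-6-oxohex-2-en-1-yl acetate, 4 methyl propiolate
Product: 5 methyl (4S,7E)-9-acetoxy-4-hydroxy-7-methylnon-7-en-2-ynoate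
Conditions: (R,R)-ProPhenol (20 mol %), Me2Zn, Ph3P=O, toluene, 0 °C
Reagents that add atoms: none
Why: Zinc–ProPhenol asymmetric alkynylation of an aldehyde, in which the dinuclear zinc alkynylide should deliver the propiolate to the Re face (this ligand antipode is the one that gives this face) and so set C1 as S.

Step 3
Reactants: 5 methyl (4S,7E)-9-acetoxy-4-hydroxy-7-methylnon-7-en-2-ynoate
Product: 6 methyl (4S,7E)-9-acetoxy-4-(TBS-oxy)-7-methylnon-7-en-2-ynoate
Conditions: TBSCl, imidazole, DMF, 0 °C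
Reagents that add atoms: TBSCl, CC(C)(C)[Si](C)(C)Cl
Why: Silylation of the secondary propargylic alcohol under mild base, which should avoid isomerisation of the hydroxy ynoate; C1 is untouched.

Step 4
Reactants: 6 methyl (4S,7E)-9-acetoxy-4-(TBS-oxy)-7-methylnon-7-en-2-ynoate
Product: 7 methyl (2Z,4S,7E)-9-acetoxy-4-(TBS-oxy)-3,7-dimethylnona-2,7-dienoate
Conditions: Me2CuLi, THF, −78 °C; MeOH, −78 °C
Reagents that add atoms: lithium dimethylcuprate, [Li+].C[Cu-]C
Why: Syn carbocupration of the ynoate and protonation with retention place the new methyl trans to the ester, which should give the Z C9=C10 alkene with the carbonyl carbon and C1 cis; the allylic acetate should not react at −78 °C.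

Step 5
Reactants: 7 methyl (2Z,4S,7E)-9-acetoxy-4-(TBS-oxy)-3,7-dimethylnona-2,7-dienoate
Product: 8 methyl (2Z,4S,7E)-9-hydroxy-4-(TBS-oxy)-3,7-dimethylnona-2,7-dienoate
Conditions: K2CO3, MeOH, 0 °C
Reagents that add atoms: none
Why: Transesterification removes the primary acetate, while the methyl ester is unchanged by methoxide exchange and the TBS ether is stable.

Step 6
Reactants: 8 methyl (2Z,4S,7E)-9-hydroxy-4-(TBS-oxy)-3,7-dimethylnona-2,7-dienoate
Product: 9 methyl (2Z,4S,7E)-4-(TBS-oxy)-3,7-dimethyl-9-oxonona-2,7-dienoate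
Conditions: MnO2, CH2Cl2, rt
Reagents that add atoms: none
Why: Chemoselective MnO2 oxidation of the primary allylic alcohol to the (E)-enal, which leaves ester and silyl ether alone.

Step 7
Reactants: 9 methyl (2Z,4S,7E)-4-(TBS-oxy)-3,7-dimethyl-9-oxonona-2,7-dienoate, 10 propargyl chloride
Product: 11 methyl (2Z,4S,7E,9R)-12-chloro-9-hydroxy-4-(TBS-oxy)-3,7-dimethyldodeca-2,7-dien-10-ynoate
Conditions: (S,S)-ProPhenol (20 mol %), Me2Zn, Ph3P=O, toluene, 0 °C
Reagents that add atoms: none
Why: Zinc–ProPhenol asymmetric alkynylation on an enal, its best substrate class: catalyst-controlled Si-face addition (ligand antipode opposite to step 2) should set C6 in the target sense (9R here) without influence from remote C1, and the zinc alkynylide should not displace the primary propargylic chloride.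

Step 8
Reactants: 11 methyl (2Z,4S,7E,9R)-12-chloro-9-hydroxy-4-(TBS-oxy)-3,7-dimethyldodeca-2,7-dien-10-ynoate
Product: 12 methyl (2Z,4S,7R,8R,9S)-12-chloro-7,8-epoxy-9-hydroxy-4-(TBS-oxy)-3,7-dimethyldodec-2-en-10-ynoate
Conditions: mCPBA, CH2Cl2, 0 °C
Reagents that add atoms: mCPBA, OOC(=O)c1cccc(Cl)c1
Why: Hydroxyl-directed peracid epoxidation: 1,3-allylic strain with the methyl cis to C6 holds the carbinol hydrogen in the alkene plane, so the hydrogen-bonded peracid should reach one face only and give the threo trans-epoxide (C5–O and C6–O syn, 4R,5R); the electron-poor enoate and the alkyne are inert.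

Step 9
Reactants: 12 methyl (2Z,4S,7R,8R,9S)-12-chloro-7,8-epoxy-9-hydroxy-4-(TBS-oxy)-3,7-dimethyldodec-2-en-10-ynoate
Product: 13 methyl (2Z,4S,7R,8R,9S)-12-chloro-7,8-epoxy-4-(TBS-oxy)-9-(TES-oxy)-3,7-dimethyldodec-2-en-10-ynoate
Conditions: TESOTf, 2,6-lutidine, CH2Cl2, −78 °C
Reagents that add atoms: TESOTf, CC[Si](CC)(CC)OS(=O)(=O)C(F)(F)F
Why: Silylation of the hindered epoxy alcohol with a silyl triflate and a non-nucleophilic base, conditions that should avoid Payne rearrangement.

Step 10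
Reactants: 13 methyl (2Z,4S,7R,8R,9S)-12-chloro-7,8-epoxy-4-(TBS-oxy)-9-(TES-oxy)-3,7-dimethyldodec-2-en-10-ynoate
Product: 14 (2Z,4S,7R,8R,9S)-12-chloro-7,8-epoxy-4-(TBS-oxy)-9-(TES-oxy)-3,7-dimethyldodec-2-en-10-yn-1-ol
Conditions: i-Bu2AlH, CH2Cl2, −78 °C
Reagents that add atoms: none
Why: 1,2-Reduction of the conjugated methyl ester to the allylic alcohol at −78 °C, where epoxide, silyl ethers and propargylic chloride should survive and the Z geometry is kept.

Step 11
Reactants: 14 (2Z,4S,7R,8R,9S)-12-chloro-7,8-epoxy-4-(TBS-oxy)-9-(TES-oxy)-3,7-dimethyldodec-2-en-10-yn-1-ol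
Product: 15 (2Z,4S,7R,8R,9S)-12-chloro-7,8-epoxy-4-(TBS-oxy)-9-(TES-oxy)-3,7-dimethyldodec-2-en-10-ynal
Conditions: Dess–Martin periodinane, pyridine, CH2Cl2, 0 °C
Reagents that add atoms: none
Why: Dess–Martin oxidation under buffered, non-isomerising conditions should give the (Z)-enal; the C1 silyl ether prevents lactol formation.

Step 12
Reactants: 15 (2Z,4S,7R,8R,9S)-12-chloro-7,8-epoxy-4-(TBS-oxy)-9-(TES-oxy)-3,7-dimethyldodec-2-en-10-ynal
Product: 17 (1S,2Z,4S,7R,8R,9S)-7,8-epoxy-10-ethenylidene-4-(TBS-oxy)-9-(TES-oxy)-3,7-dimethylcyclodec-2-en-1-ol, via propargylic iodide 16 (not isolated)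
Conditions: NaI, acetone, rt; then CrCl2, THF–DMF, rt, slow addition to 2 mM
Reagents that add atoms: NaI, [Na+].[I-] (iodine of intermediate 16 only)
Why: Finkelstein exchange gives the propargylic iodide, which takes up two equivalents of divalent chromium to a propargylchromium species with the metal on the primary carbon C13; this adds to the tethered C8 aldehyde through a closed six-membered SE2' transition state, so that the γ-carbon C7 bonds to C8 and the allene C7=C11=C13 is left exocyclic. The closest known reaction type is the Nozaki–Hiyama (chromium Barbier) allenylation of aldehydes by γ-substituted propargylic halides, together with the chromium Barbier closure of ten-membered germacrane rings from allylic halides. The ten-membered carbocycle closes in a 10-exo-trig manner at the aldehyde carbon, under high dilution. The new stereocentre C8 is set by substrate control: 1,3-allylic strain across the Z alkene holds the hydrogens of C1 and of the s-trans aldehyde in the alkene plane, the tether leaves C1 on one face, C7 should reach C8 from that face, and the oxygen then ends on the face of the C1 silyloxy group (8S, ring C1 S). The step needs γ-selectivity (C7 against C13) and chemoselectivity: the first should follow from the metal sitting on the unhindered primary carbon and from the strain of the alternative twelve-membered cycloalkyne, the second from the inertness of epoxide and silyl ethers to CrCl2 and from the poor leaving-group ability of the C6 silyloxy group, which should suppress 1,4-elimination.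

Step 13
Reactants: 17 (1S,2Z,4S,7R,8R,9S)-7,8-epoxy-10-ethenylidene-4-(TBS-oxy)-9-(TES-oxy)-3,7-dimethylcyclodec-2-en-1-ol, 18 tigloyl chloride
Product: 19 (1S,2Z,4S,7R,8R,9S)-7,8-epoxy-10-ethenylidene-4-(TBS-oxy)-9-(TES-oxy)-3,7-dimethylcyclodec-2-en-1-yl (E)-2-methylbut-2-enoate
Conditions: Et3N, DMAP, CH2Cl2, 0 °C
Reagents that add atoms: none
Why: DMAP-catalysed acylation of the secondary alcohol by the acid chloride, with retention at C8 and no risk to the E geometry of the tiglate.

Step 14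
Reactants: 19 (1S,2Z,4S,7R,8R,9S)-7,8-epoxy-10-ethenylidene-4-(TBS-oxy)-9-(TES-oxy)-3,7-dimethylcyclodec-2-en-1-yl (E)-2-methylbut-2-enoate
Product: 20 (1S,2Z,4S,7R,8R,9S)-7,8-epoxy-10-ethenylidene-9-hydroxy-4-(TBS-oxy)-3,7-dimethylcyclodec-2-en-1-yl (E)-2-methylbut-2-enoate
Conditions: HF·pyridine, pyridine, THF, 0 °C
Reagents that add atoms: none
Why: Fluoride-mediated desilylation, in which the triethylsilyl ether should go much faster than the tert-butyldimethylsilyl ether and the pyridine buffer should spare the epoxide.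

Step 15
Reactants: 20 (1S,2Z,4S,7R,8R,9S)-7,8-epoxy-10-ethenylidene-9-hydroxy-4-(TBS-oxy)-3,7-dimethylcyclodec-2-en-1-yl (E)-2-methylbut-2-enoate
Product: 21 (1S,4R,5R,6S,8S,9Z)-13-chloro-4,5-epoxy-1-(TBS-oxy)-8-tigloyloxygermacra-7(11),9-dien-12,6-olide
Conditions: PdCl2 (5 mol %), CuCl2, CO (1 atm), propylene oxide, THF, rt
Reagents that add atoms: carbon monoxide, [C-]#[O+]; CuCl2, Cl[Cu]Cl
Why: Palladium-catalysed chlorocyclocarbonylation of a 2,3-allenol: the free C6 hydroxyl, CO and divalent palladium should build the lactone carbonyl on the central allene carbon C11 while chloride ends on C13, with CuCl2 reoxidising palladium. Only the C6 hydroxyl can close the five-membered ring, which fixes the C7=C11 double bond; propylene oxide traps HCl to protect the epoxide, and C6 is not touched.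

Step 16
Reactants: 21 (1S,4R,5R,6S,8S,9Z)-13-chloro-4,5-epoxy-1-(TBS-oxy)-8-tigloyloxygermacra-7(11),9-dien-12,6-olide
Product: 22 (1S,4R,5R,6S,8S,9Z)-13-acetoxy-4,5-epoxy-1-(TBS-oxy)-8-tigloyloxygermacra-7(11),9-dien-12,6-olide
Conditions: KOAc, 18-crown-6, MeCN, rt
Reagents that add atoms: potassium acetate, CC(=O)[O-].[K+]
Why: SN2 displacement of the primary allylic chloride by acetate; SN2' attack is blocked at the fully substituted C7.

Step 17
Reactants: 22 (1S,4R,5R,6S,8S,9Z)-13-acetoxy-4,5-epoxy-1-(TBS-oxy)-8-tigloyloxygermacra-7(11),9-dien-12,6-olide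
Product: 23 (1S,4R,5R,6S,8S,9Z)-13-acetoxy-4,5-epoxy-1-hydroxy-8-tigloyloxygermacra-7(11),9-dien-12,6-olide
Conditions: HF·pyridine, pyridine, THF, 0 °C to rt
Reagents that add atoms: none
Why: Buffered fluoride desilylation of the secondary TBS ether, which should leave the epoxide, both esters and the butenolide intact and give the target.

**Compound list**

1 | geranyl acetate | CC(=O)OC/C=C(\C)CCC=C(C)C | starting material
2 | 6,7-epoxygeranyl acetate (racemic epoxide) | CC(=O)OC/C=C(\C)CCC1OC1(C)C | intermediate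
3 | (2E)-3-methyl-6-oxohex-2-en-1-yl acetate | CC(=O)OC/C=C(\C)CCC=O | intermediate
4 | methyl propiolate | C#CC(=O)OC | starting material
5 | methyl (4S,7E)-9-acetoxy-4-hydroxy-7-methylnon-7-en-2-ynoate | COC(=O)C#C[C@@H](O)CC/C(C)=C/COC(C)=O | intermediate
6 | methyl (4S,7E)-9-acetoxy-4-(TBS-oxy)-7-methylnon-7-en-2-ynoate | COC(=O)C#C[C@@H](O[Si](C)(C)C(C)(C)C)CC/C(C)=C/COC(C)=O | intermediate
7 | methyl (2Z,4S,7E)-9-acetoxy-4-(TBS-oxy)-3,7-dimethylnona-2,7-dienoate | COC(=O)/C=C(/C)[C@@H](O[Si](C)(C)C(C)(C)C)CC/C(C)=C/COC(C)=O | intermediate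
8 | methyl (2Z,4S,7E)-9-hydroxy-4-(TBS-oxy)-3,7-dimethylnona-2,7-dienoate | COC(=O)/C=C(/C)[C@@H](O[Si](C)(C)C(C)(C)C)CC/C(C)=C/CO | intermediate
9 | methyl (2Z,4S,7E)-4-(TBS-oxy)-3,7-dimethyl-9-oxonona-2,7-dienoate | COC(=O)/C=C(/C)[C@@H](O[Si](C)(C)C(C)(C)C)CC/C(C)=C/C=O | intermediate
10 | propargyl chloride (3-chloroprop-1-yne) | C#CCCl | starting material
11 | methyl (2Z,4S,7E,9R)-12-chloro-9-hydroxy-4-(TBS-oxy)-3,7-dimethyldodeca-2,7-dien-10-ynoate | COC(=O)/C=C(/C)[C@@H](O[Si](C)(C)C(C)(C)C)CC/C(C)=C/[C@@H](O)C#CCCl | intermediate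
12 | methyl (2Z,4S,7R,8R,9S)-12-chloro-7,8-epoxy-9-hydroxy-4-(TBS-oxy)-3,7-dimethyldodec-2-en-10-ynoate | COC(=O)/C=C(/C)[C@@H](O[Si](C)(C)C(C)(C)C)CC[C@@]1(C)O[C@@H]1[C@@H](O)C#CCCl | intermediate
13 | methyl (2Z,4S,7R,8R,9S)-12-chloro-7,8-epoxy-4-(TBS-oxy)-9-(TES-oxy)-3,7-dimethyldodec-2-en-10-ynoate | COC(=O)/C=C(/C)[C@@H](O[Si](C)(C)C(C)(C)C)CC[C@@]1(C)O[C@@H]1[C@@H](O[Si](CC)(CC)CC)C#CCCl | intermediate
14 | (2Z,4S,7R,8R,9S)-12-chloro-7,8-epoxy-4-(TBS-oxy)-9-(TES-oxy)-3,7-dimethyldodec-2-en-10-yn-1-ol | OC/C=C(/C)[C@@H](O[Si](C)(C)C(C)(C)C)CC[C@@]1(C)O[C@@H]1[C@@H](O[Si](CC)(CC)CC)C#CCCl | intermediate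
15 | (2Z,4S,7R,8R,9S)-12-chloro-7,8-epoxy-4-(TBS-oxy)-9-(TES-oxy)-3,7-dimethyldodec-2-en-10-ynal | O=C/C=C(/C)[C@@H](O[Si](C)(C)C(C)(C)C)CC[C@@]1(C)O[C@@H]1[C@@H](O[Si](CC)(CC)CC)C#CCCl | intermediate
16 | (2Z,4S,7R,8R,9S)-7,8-epoxy-12-iodo-4-(TBS-oxy)-9-(TES-oxy)-3,7-dimethyldodec-2-en-10-ynal | O=C/C=C(/C)[C@@H](O[Si](C)(C)C(C)(C)C)CC[C@@]1(C)O[C@@H]1[C@@H](O[Si](CC)(CC)CC)C#CCI | intermediate
17 | (1S,2Z,4S,7R,8R,9S)-7,8-epoxy-10-ethenylidene-4-(TBS-oxy)-9-(TES-oxy)-3,7-dimethylcyclodec-2-en-1-ol | O[C@H]1/C=C(/C)[C@@H](O[Si](C)(C)C(C)(C)C)CC[C@@]2(C)O[C@@H]2[C@@H](O[Si](CC)(CC)CC)C1=C=C | intermediate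
18 | tigloyl chloride, (E)-2-methylbut-2-enoyl chloride | C/C=C(\C)C(=O)Cl | starting material
19 | (1S,2Z,4S,7R,8R,9S)-7,8-epoxy-10-ethenylidene-4-(TBS-oxy)-9-(TES-oxy)-3,7-dimethylcyclodec-2-en-1-yl (E)-2-methylbut-2-enoate | C/C=C(\C)C(=O)O[C@H]1/C=C(/C)[C@@H](O[Si](C)(C)C(C)(C)C)CC[C@@]2(C)O[C@@H]2[C@@H](O[Si](CC)(CC)CC)C1=C=C | intermediate
20 | (1S,2Z,4S,7R,8R,9S)-7,8-epoxy-10-ethenylidene-9-hydroxy-4-(TBS-oxy)-3,7-dimethylcyclodec-2-en-1-yl (E)-2-methylbut-2-enoate | C/C=C(\C)C(=O)O[C@H]1/C=C(/C)[C@@H](O[Si](C)(C)C(C)(C)C)CC[C@@]2(C)O[C@@H]2[C@@H](O)C1=C=C | intermediate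
21 | (1S,4R,5R,6S,8S,9Z)-13-chloro-4,5-epoxy-1-(TBS-oxy)-8-tigloyloxygermacra-7(11),9-dien-12,6-olide | C/C=C(\C)C(=O)O[C@H]1/C=C(/C)[C@@H](O[Si](C)(C)C(C)(C)C)CC[C@@]2(C)O[C@@H]2[C@H]2OC(=O)C(CCl)=C12 | intermediate
22 | (1S,4R,5R,6S,8S,9Z)-13-acetoxy-4,5-epoxy-1-(TBS-oxy)-8-tigloyloxygermacra-7(11),9-dien-12,6-olide | C/C=C(\C)C(=O)O[C@H]1/C=C(/C)[C@@H](O[Si](C)(C)C(C)(C)C)CC[C@@]2(C)O[C@@H]2[C@H]2OC(=O)C(COC(C)=O)=C12 | intermediate
23 | (1S,4R,5R,6S,8S,9Z)-13-acetoxy-4,5-epoxy-1-hydroxy-8-tigloyloxygermacra-7(11),9-dien-12,6-olide | C/C=C(\C)C(=O)O[C@H]1/C=C(/C)[C@@H](O)CC[C@@]2(C)O[C@@H]2[C@H]2OC(=O)C(COC(C)=O)=C12 | target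

**Totals and risks**

Total step count: 17. Longest linear sequence: 17 steps (from geranyl acetate).

Steps most likely to fail:

1. Step 12. The ring closure is the least precedented step, and its facial bias rests only on conformational relay from C1, so the aldehyde may be attacked on the wrong face and give the C8 epimer. The fallback sets out from 15 and comes back at 19. The epimeric cyclodecenol, (1R,2Z,4S,7R,8R,9S)-7,8-epoxy-10-ethenylidene-4-(TBS-oxy)-9-(TES-oxy)-3,7-dimethylcyclodec-2-en-1-ol F1, is not acylated with 18. It is esterified with tiglic acid under Mitsunobu conditions (PPh3, diisopropyl azodicarboxylate, toluene, 0 °C), which inverts C8 and should deliver 19 directly.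

2. Step 15. The acid and the CuCl2 may open the trisubstituted epoxide, or transient zerovalent palladium may ionise the allylic tiglate, before the lactone closes. The fallback sets out from 20 and comes back at 22, without CO or acid.
   - N-Iodosuccinimide (MeCN, 0 °C) closes the C6 hydroxyl onto the allene terminus (5-endo iodoetherification) to the fused 3-iodo-2,5-dihydrofuran F2.
   - Allylic oxidation of the ring OCH2 (CrO3, 3,5-dimethylpyrazole, CH2Cl2, −20 °C) gives the α-iodobutenolide F3.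
   - Stille coupling with (tributylstannyl)methanol (Pd2(dba)3, AsPh3, CuI, NMP, rt) gives the α-(hydroxymethyl)butenolide F4.
   - Acetylation (Ac2O, pyridine) gives 22.
   - Here the lactone carbonyl is the former allene terminus and the CH2O carbon comes from the stannane, which leads to the same constitution.

3. Step 7. The chloropropynyl zinc species may add with poor enantiofacial control, or may decompose before it adds. The fallback sets out from 9 and comes back at 11.
   - Lithium 3-chloropropynide (propargyl chloride, n-BuLi, THF, −90 °C) adds to the enal and gives the carbinol as a mixture of C9 epimers, methyl (2Z,4S,7E)-12-chloro-9-hydroxy-4-(TBS-oxy)-3,7-dimethyldodeca-2,7-dien-10-ynoate F5.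
   - Dess–Martin oxidation gives the ynone, methyl (2Z,4S,7E)-12-chloro-4-(TBS-oxy)-3,7-dimethyl-9-oxododeca-2,7-dien-10-ynoate F6.
   - CBS reduction with the (R)-methyl oxazaborolidine and BH3·SMe2 (alkynyl as the small group) should then give 11.

**Further compounds**

F1 | step 12 | (1R,2Z,4S,7R,8R,9S)-7,8-epoxy-10-ethenylidene-4-(TBS-oxy)-9-(TES-oxy)-3,7-dimethylcyclodec-2-en-1-ol (C8 epimer of 17) | O[C@@H]1/C=C(/C)[C@@H](O[Si](C)(C)C(C)(C)C)CC[C@@]2(C)O[C@@H]2[C@@H](O[Si](CC)(CC)CC)C1=C=C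
F2 | step 15 | fused 3-iodo-2,5-dihydrofuran (O6–CH2 ether ring, iodine on C11) of the ten-membered tiglate | C/C=C(\C)C(=O)O[C@H]1/C=C(/C)[C@@H](O[Si](C)(C)C(C)(C)C)CC[C@@]2(C)O[C@@H]2[C@H]2OCC(I)=C12
F3 | step 15 | fused α-iodobutenolide | C/C=C(\C)C(=O)O[C@H]1/C=C(/C)[C@@H](O[Si](C)(C)C(C)(C)C)CC[C@@]2(C)O[C@@H]2[C@H]2OC(=O)C(I)=C12
F4 | step 15 | fused α-(hydroxymethyl)butenolide (13-hydroxy analogue of 22) | C/C=C(\C)C(=O)O[C@H]1/C=C(/C)[C@@H](O[Si](C)(C)C(C)(C)C)CC[C@@]2(C)O[C@@H]2[C@H]2OC(=O)C(CO)=C12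
F5 | step 7 | methyl (2Z,4S,7E)-12-chloro-9-hydroxy-4-(TBS-oxy)-3,7-dimethyldodeca-2,7-dien-10-ynoate (mixture of C9 epimers) | COC(=O)/C=C(/C)[C@@H](O[Si](C)(C)C(C)(C)C)CC/C(C)=C/C(O)C#CCCl
F6 | step 7 | methyl (2Z,4S,7E)-12-chloro-4-(TBS-oxy)-3,7-dimethyl-9-oxododeca-2,7-dien-10-ynoate | COC(=O)/C=C(/C)[C@@H](O[Si](C)(C)C(C)(C)C)CC/C(C)=C/C(=O)C#CCCl
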